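The plan rests on opening the pyran ring (ring C) of the top unit at O1. That oxygen sits on ring A carbon C8a, meta to the oxygens on C5 and C7. This is the position at which a 3,5-dialkoxyphenyl ketone bears its acyl group. A Baeyer–Villiger oxidation of a (3R)-4,6-bis(benzyloxy)-3-arylindan-1-one, whose aryl group is C8 of the complete mid–bottom dimer, inserts O1 by aryl migration. It forms O1–C8a and O1–C2 in one operation and leaves the future C4 untouched. The lactone then takes up O3 at its enolate carbon and ring B at its acyl carbon. In the precursor both phloroglucinol rings are fully substituted (Br at mid C6 and bottom C8).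

Key step: step 15

Remarks on the chemistry
- **Names.** Top, mid and bottom are the three flavan units, with flavan numbering; ring B of every unit is α. EC* is the 3-O-TBS-5,7,3',4'-tetra-O-benzyl-(−)-epicatechin core. CAT* is the 3,5,7,3',4'-penta-O-benzyl-(+)-catechin core.
- **Structure check.** The target is epicatechin 3-O-gallate-(4β→8)-epicatechin 3-O-gallate-(4β→6)-catechin. The descriptors are top 2R,3R,4R; mid 2R,3R,4S; bottom 2R,3S. C3 of the indanone is R and has the geometry of top C4.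
- **Mid O3 as a silyl ether.** A gallate ester at mid O3 would not survive the aryllithium, hydroxide and Grignard steps. Both gallates are therefore installed together at the end.
- **Bromine at mid C6.** It stops self-condensation in the interflavan coupling. It also removes the last C–H from a trialkoxy ring before the peracid step.
- **Order of assembly.** The indanone is built on the mid monomer and the bottom unit is attached afterwards. The palladium step then meets only one C–Br bond, and no strong acid is needed anywhere.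
- **Sense of induction.** One calibration run settles which MonoPhos enantiomer gives the 3R indanone. The C3 epimer is a diastereomer and should be removable by chromatography.

Step 1
Reactants: 1 (−)-epicatechin
Product: 2 5,7,3',4'-tetra-O-benzyl-(−)-epicatechin (2R,3R; 3-OH free)
Conditions: BnBr (4.4 equiv), K2CO3, DMF, 0 °C to rt, Ar
Reagents that add atoms: benzyl bromide, BrCc1ccccc1
Why: Williamson ether synthesis in which K2CO3 deprotonates only the four phenols, so the C3 alcohol stays free and C2 and C3 are not touched.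

Step 2
Reactants: 2 5,7,3',4'-tetra-O-benzyl-(−)-epicatechin
Product: 3 EC* (3-O-TBS ether of 2)
Conditions: TBSOTf, 2,6-lutidine, CH2Cl2, 0 °C
Reagents that add atoms: tert-butyldimethylsilyl triflate, CC(C)(C)[Si](C)(C)OS(=O)(=O)C(F)(F)F
Why: Silylation of the hindered axial C3 alcohol with a silyl triflate gives an ether inert to organolithium, hydroxide, palladium, rhodium, peracid and Grignard reagents.

Step 3
Reactants: 3 EC*
Product: 4 4β-(2-ethoxyethoxy)-EC* (2,3-cis-3,4-trans)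
Conditions: DDQ, 2-ethoxyethanol, CH2Cl2, rt
Reagents that add atoms: 2-ethoxyethanol, CCOCCO
Why: DDQ benzylic oxidation removes hydride from C4, and the alkoxy-stabilised cation is captured by the alcohol on the β face, anti to the α-oriented C3 silyloxy and C2 aryl groups, which sets the 3,4-trans ether used later as leaving group.

Step 4
Reactants: 4 4β-(2-ethoxyethoxy)-EC*
Product: 5 8-bromo-4β-(2-ethoxyethoxy)-EC*
Conditions: NBS (1.0 equiv), CH2Cl2, −78 to −20 °C
Reagents that add atoms: N-bromosuccinimide, O=C1CCC(=O)N1Br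
Why: Electrophilic aromatic bromination takes place at C8, the most nucleophilic position of 5,7-di-O-benzyl flavans, when one equivalent of NBS is used cold.

Step 5
Reactants: 5 8-bromo-4β-(2-ethoxyethoxy)-EC*
Product: 7 8-formyl-4β-(2-ethoxyethoxy)-EC*, via 8-lithio flavan 6 (not isolated)
Conditions: n-BuLi, THF, −78 °C; DMF; H2O quench
Reagents that add atoms: N,N-dimethylformamide, CN(C)C=O
Why: Bromine–lithium exchange followed by formylation of the aryllithium with DMF is fast at −78 °C and leaves benzyl, silyl and alkyl ethers alone.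

Step 6
Reactants: 8 3,5-bis(benzyloxy)acetophenone
Product: 9 2-bromo-3,5-bis(benzyloxy)acetophenone
Conditions: NBS, MeCN, 0 °C to rt
Reagents that add atoms: N-bromosuccinimide, O=C1CCC(=O)N1Br
Why: Electrophilic bromination goes to C2, which is ortho and para to the two benzyloxy groups and less crowded than C4 between them.

Step 7
Reactants: 7 8-formyl-4β-(2-ethoxyethoxy)-EC*; 9 2-bromo-3,5-bis(benzyloxy)acetophenone
Product: 10 (E)-1-[2-bromo-3,5-bis(benzyloxy)phenyl]-3-[4β-(2-ethoxyethoxy)-EC*-8-yl]prop-2-en-1-one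
Conditions: KOH, EtOH–THF, rt to 40 °C
Reagents that add atoms: none
Why: Claisen–Schmidt condensation of a methyl ketone with a non-enolisable aldehyde gives the E-enone after E1cB loss of water, as is usual for 2,4,6-trialkoxybenzaldehydes.

Step 8
Reactants: 10 bromochalcone
Product: 11 the 2'-(pinacolatoboryl) analogue of chalcone 10
Conditions: B2pin2, Pd(OAc)2, SPhos, KOAc, 1,4-dioxane, 80 °C
Reagents that add atoms: bis(pinacolato)diboron, CC1(C)OB(OC1(C)C)B1OC(C)(C)C(C)(C)O1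
Why: Miyaura borylation, in which zerovalent palladium inserts into the only C–Br bond of the molecule, activated by the ortho acyl group, and the bulky biaryl phosphine copes with the two ortho substituents.

Step 9
Reactants: 11 borylchalcone
Product: 12 (3R)-4,6-bis(benzyloxy)-3-[4β-(2-ethoxyethoxy)-EC*-8-yl]indan-1-one
Conditions: [RhCl(C2H4)2]2, MonoPhos (whichever enantiomer leads to the 3R indanone), aq K3PO4, toluene, 40 °C
Reagents that add atoms: none
Why: Asymmetric intramolecular 1,4-addition of an arylboronate to an enone with monovalent rhodium (Hayashi–Miyaura type, known for 2'-boryl chalcones giving 3-aryl-1-indanones) closes the C3–C3a bond, and the phosphoramidite selects the enone face and so sets C3 as R.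

Step 10
Reactants: 12 indanone on the mid monomer
Product: 13 (3R)-4,6-bis(benzyloxy)-3-[6-bromo-4β-(2-ethoxyethoxy)-EC*-8-yl]indan-1-one
Conditions: NBS (1.0 equiv), CH2Cl2, −40 to 0 °C, dark
Reagents that add atoms: N-bromosuccinimide, O=C1CCC(=O)N1Br
Why: Electrophilic bromination picks mid C6, the only C–H flanked ortho, ortho and para by three ether oxygens, while the indanone ring is deactivated by its carbonyl group.

Step 11
Reactants: 14 (+)-catechin
Product: 15 5,7,3',4'-tetra-O-benzyl-(+)-catechin (2R,3S; 3-OH free)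
Conditions: BnBr (4.4 equiv), K2CO3, DMF, 0 °C to rt, Ar
Reagents that add atoms: benzyl bromide, BrCc1ccccc1
Why: Williamson ether synthesis selective for the four phenols, as in step 1.

Step 12
Reactants: 15 5,7,3',4'-tetra-O-benzyl-(+)-catechin
Product: 16 CAT* (3,5,7,3',4'-penta-O-benzyl-(+)-catechin)
Conditions: NaH, BnBr, DMF, 0 °C to rt
Reagents that add atoms: benzyl bromide, BrCc1ccccc1
Why: Williamson benzylation of the sodium alkoxide masks the one hydroxyl that must end free, in a form removed by the final hydrogenolysis.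

Step 13
Reactants: 16 CAT*
Product: 17 8-bromo-CAT*
Conditions: NBS (1.0 equiv), CH2Cl2, −78 to −20 °C
Reagents that add atoms: N-bromosuccinimide, O=C1CCC(=O)N1Br
Why: Electrophilic bromination at the more nucleophilic C8 blocks this position, so that only C6 can act as the nucleophile in the next step.

Step 14
Reactants: 13 brominated indanone with the C4 leaving group; 17 8-bromo-CAT* (2.5 equiv, the excess to be recovered)
Product: 18 (3R)-4,6-bis(benzyloxy)-3-arylindan-1-one, aryl = C8 of 6-bromo-EC*-(4β→6)-8-bromo-CAT*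
Conditions: Me3SiOTf (0.3 equiv), CH2Cl2, −78 to −30 °C
Reagents that add atoms: none
Why: Lewis-acid-promoted Friedel–Crafts flavan coupling, in which ionisation of the C4 ether gives a benzylic cation that C6 of the halogen-capped nucleophile attacks on the β face, anti to the C3 silyloxy and C2 aryl groups, which sets mid C4 as 4β.

Step 15
Reactants: 18 indanone precursor
Product: 20 (4R)-5,7-bis(benzyloxy)-4-arylchroman-2-one on the same brominated dimer, via Criegee adduct 19 (not isolated)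
Conditions: mCPBA (2.5 equiv), CF3CO2H (1 equiv), CH2Cl2, 0 °C, dark
Reagents that add atoms: 3-chloroperbenzoic acid, OOC(=O)c1cccc(Cl)c1
Why: Acid-assisted addition of the peracid to the sterically open C1 carbonyl gives the Criegee adduct 19, in which aryl carbon C7a, antiperiplanar to the O–O bond, shifts from C1 to oxygen as 3-chlorobenzoate leaves; the closest known reaction type is the Baeyer–Villiger oxidation of 3-aryl-1-indanones to 4-aryl-3,4-dihydrocoumarins. Ring C of the top unit arises by ring expansion from five to six members through this 1,2-shift and not by a cyclisation, and O1–C8a and O1–C2 are both in place after it. No stereocentre is created, and indanone C3, which takes no part in the bond changes, becomes top C4 (R) unchanged. Regioselectivity (aryl against CH2 migration) rests on the intrinsic order aryl over primary alkyl, which acid catalysis reinforces, because the two benzyloxy groups are meta to C7a and neither help nor seriously slow the shift. Chemoselectivity (ketone against arenes) is built into the substrate: both phloroglucinol rings are hexasubstituted and carry bromine, the indanone ring is deactivated by the carbonyl group, and there is no C4 leaving group, ester or free hydroxyl. The limited charge of a mild peracid, used cold and in the dark, should spare the catechol-ether B rings and the newly formed aryl ester ring.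

Step 16
Reactants: 20 top-ring lactone
Product: 22 (3R,4R)-3-hydroxy derivative of lactone 20 (3,4-trans), via potassium lactone enolate 21 (not isolated)
Conditions: KN(SiMe3)2, THF, −78 °C; 2-(phenylsulfonyl)-3-phenyloxaziridine; AcOH quench
Reagents that add atoms: 2-(phenylsulfonyl)-3-phenyloxaziridine, O=S(=O)(N1OC1c1ccccc1)c1ccccc1
Why: Enolate hydroxylation with an N-sulfonyloxaziridine delivers oxygen to the enolate face opposite the very large pseudo-axial C4 aryl group, which sets C3 as R, trans to C4.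

Step 17
Reactants: 22 3-hydroxy lactone
Product: 23 3-O-TBS ether of 22
Conditions: TBSOTf, 2,6-lutidine, CH2Cl2, 0 °C
Reagents that add atoms: tert-butyldimethylsilyl triflate, CC(C)(C)[Si](C)(C)OS(=O)(=O)C(F)(F)F
Why: Silyl triflate silylation under non-epimerising conditions protects O3 and puts a bulky group on the α face for the later reduction.

Step 18
Reactants: 24 4-bromocatechol
Product: 25 4-bromo-1,2-bis(benzyloxy)benzene
Conditions: BnBr, K2CO3, DMF, 60 °C
Reagents that add atoms: benzyl bromide, BrCc1ccccc1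
Why: Williamson ether synthesis on both phenols.

Step 19
Reactants: 23 3-silyloxy lactone; 25 4-bromo-1,2-bis(benzyloxy)benzene
Product: 27 2-[3,4-bis(benzyloxy)phenyl]-2-hydroxy hemiketal of the top ring (C2 epimers in equilibrium with the open keto phenol), via 3,4-bis(benzyloxy)phenylmagnesium bromide 26 (not isolated)
Conditions: 25, Mg, THF, 40 °C; then 23, THF, −78 to −20 °C; H2O quench
Reagents that add atoms: none
Why: Grignard addition to the activated aryl-ester lactone should stop after one addition, because the ketone released is a deactivated 4-alkoxyaryl ketone flanked by a silyloxy and a diarylmethyl group, and a magnesium rather than a lithium reagent avoids halogen–metal exchange with the two aryl bromides.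

Step 20
Reactants: 27 hemiketal
Product: 28 EC*-(4β→8)-6-bromo-EC*-(4β→6)-8-bromo-CAT* (top 2R,3R,4R)
Conditions: Et3SiH (10 equiv), Me3SiOTf (0.5 equiv), CH2Cl2, −78 to −40 °C
Reagents that add atoms: none
Why: Ionic hydrogenation of a hemiketal through its 2-aryl oxocarbenium ion (as in the silane reduction of C-aryl glycoside hemiketals), where allylic strain with ring B and peri strain with O5 hold the C3 silyloxy and C4 aryl groups trans-diaxial, so hydride should enter axially on the β face, anti to the adjacent silyloxy group, and set C2 as R (2,3-cis).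

Step 21
Reactants: 28 bis-silyl trimer
Product: 29 top-3,mid-3-diol (both TBS groups removed)
Conditions: Bu4NF, THF, rt to 45 °C
Reagents that add atoms: none
Why: Fluoride-induced desilylation frees only the two hydroxyls meant for acylation, and nothing base-sensitive is present.

Step 22
Reactants: 29 diol; 30 3,4,5-tris(benzyloxy)benzoic acid (4 equiv)
Product: 31 top-3,mid-3-bis-O-[3,4,5-tris(benzyloxy)benzoyl] trimer (nineteen benzyl groups and two bromines)
Conditions: DCC, DMAP, CH2Cl2, rt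
Reagents that add atoms: none
Why: Steglich esterification, established for the axial 3-hydroxyls of benzylated procyanidins, acylates both alcohols in one operation with retention at C3.

Step 23
Reactants: 31 fully protected digallate
Product: 32 target CNP0154615.1
Conditions: H2 (1 atm), Pd(OH)2/C, NaOAc (2.2 equiv), THF–MeOH–H2O, rt
Reagents that add atoms: none
Why: Catalytic hydrogenolysis cleaves all benzyl ethers and both aryl C–Br bonds in one operation, while acetate takes up the HBr so that the acid-labile interflavan bonds and the gallate esters should survive.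

Compound list
1 | (−)-epicatechin | O[C@@H]1Cc2c(O)cc(O)cc2O[C@@H]1c1ccc(O)c(O)c1 | starting material
2 | 5,7,3',4'-tetra-O-benzyl-(−)-epicatechin | c1c(OCc9ccccc9)cc(OCc9ccccc9)c2c1O[C@H](c8ccc(OCc9ccccc9)c(OCc9ccccc9)c8)[C@H](O)C2 | intermediate
3 | EC* (3-O-TBS-5,7,3',4'-tetra-O-benzyl-epicatechin) | c1c(OCc9ccccc9)cc(OCc9ccccc9)c2c1O[C@H](c8ccc(OCc9ccccc9)c(OCc9ccccc9)c8)[C@H](O[Si](C)(C)C(C)(C)C)C2 | intermediate
4 | 4β-(2-ethoxyethoxy)-EC* | c1c(OCc9ccccc9)cc(OCc9ccccc9)c2c1O[C@H](c8ccc(OCc9ccccc9)c(OCc9ccccc9)c8)[C@H](O[Si](C)(C)C(C)(C)C)[C@H]2OCCOCC | intermediate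
5 | 8-bromo-4β-(2-ethoxyethoxy)-EC* | Brc1c(OCc9ccccc9)cc(OCc9ccccc9)c2c1O[C@H](c8ccc(OCc9ccccc9)c(OCc9ccccc9)c8)[C@H](O[Si](C)(C)C(C)(C)C)[C@H]2OCCOCC | intermediate
6 | 8-lithio-4β-(2-ethoxyethoxy)-EC* (not isolated) | [Li]c1c(OCc9ccccc9)cc(OCc9ccccc9)c2c1O[C@H](c8ccc(OCc9ccccc9)c(OCc9ccccc9)c8)[C@H](O[Si](C)(C)C(C)(C)C)[C@H]2OCCOCC | intermediate
7 | 8-formyl-4β-(2-ethoxyethoxy)-EC* | O=Cc1c(OCc9ccccc9)cc(OCc9ccccc9)c2c1O[C@H](c8ccc(OCc9ccccc9)c(OCc9ccccc9)c8)[C@H](O[Si](C)(C)C(C)(C)C)[C@H]2OCCOCC | intermediate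
8 | 3,5-bis(benzyloxy)acetophenone | CC(=O)c1cc(OCc9ccccc9)cc(OCc9ccccc9)c1 | starting material
9 | 2-bromo-3,5-bis(benzyloxy)acetophenone | CC(=O)c1cc(OCc9ccccc9)cc(OCc9ccccc9)c1Br | intermediate
10 | (E)-2'-bromochalcone of 7 and 9 | c1c(OCc9ccccc9)cc(OCc9ccccc9)c(Br)c1C(=O)/C=C/c1c(OCc9ccccc9)cc(OCc9ccccc9)c2c1O[C@H](c8ccc(OCc9ccccc9)c(OCc9ccccc9)c8)[C@H](O[Si](C)(C)C(C)(C)C)[C@H]2OCCOCC | intermediate
11 | (E)-2'-(pinacolatoboryl)chalcone | c1c(OCc9ccccc9)cc(OCc9ccccc9)c(B3OC(C)(C)C(C)(C)O3)c1C(=O)/C=C/c1c(OCc9ccccc9)cc(OCc9ccccc9)c2c1O[C@H](c8ccc(OCc9ccccc9)c(OCc9ccccc9)c8)[C@H](O[Si](C)(C)C(C)(C)C)[C@H]2OCCOCC | intermediate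
12 | (3R)-4,6-bis(benzyloxy)-3-[4β-(2-ethoxyethoxy)-EC*-8-yl]indan-1-one | c1c(OCc9ccccc9)cc(OCc9ccccc9)c2c1C(=O)C[C@H]2c1c(OCc9ccccc9)cc(OCc9ccccc9)c2c1O[C@H](c8ccc(OCc9ccccc9)c(OCc9ccccc9)c8)[C@H](O[Si](C)(C)C(C)(C)C)[C@H]2OCCOCC | intermediate
13 | mid-C6 bromide of 12 | c1c(OCc9ccccc9)cc(OCc9ccccc9)c2c1C(=O)C[C@H]2c1c(OCc9ccccc9)c(Br)c(OCc9ccccc9)c2c1O[C@H](c8ccc(OCc9ccccc9)c(OCc9ccccc9)c8)[C@H](O[Si](C)(C)C(C)(C)C)[C@H]2OCCOCC | intermediate
14 | (+)-catechin | O[C@H]1Cc2c(O)cc(O)cc2O[C@@H]1c1ccc(O)c(O)c1 | starting material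
15 | 5,7,3',4'-tetra-O-benzyl-(+)-catechin | c1c(OCc9ccccc9)cc2O[C@H](c8ccc(OCc9ccccc9)c(OCc9ccccc9)c8)[C@@H](O)Cc2c1OCc9ccccc9 | intermediate
16 | CAT* (3,5,7,3',4'-penta-O-benzyl-(+)-catechin) | c1c(OCc9ccccc9)cc2O[C@H](c8ccc(OCc9ccccc9)c(OCc9ccccc9)c8)[C@@H](OCc9ccccc9)Cc2c1OCc9ccccc9 | intermediate
17 | 8-bromo-CAT* | c1c(OCc9ccccc9)c(Br)c2O[C@H](c8ccc(OCc9ccccc9)c(OCc9ccccc9)c8)[C@@H](OCc9ccccc9)Cc2c1OCc9ccccc9 | intermediate
18 | key-step precursor: (3R)-4,6-bis(benzyloxy)-3-arylindan-1-one, aryl = C8 of 6-bromo-EC*-(4β→6)-8-bromo-CAT* | c1c(OCc9ccccc9)cc(OCc9ccccc9)c2c1C(=O)C[C@H]2c1c(OCc9ccccc9)c(Br)c(OCc9ccccc9)c2c1O[C@H](c8ccc(OCc9ccccc9)c(OCc9ccccc9)c8)[C@H](O[Si](C)(C)C(C)(C)C)[C@H]2c1c(OCc9ccccc9)c(Br)c2O[C@H](c8ccc(OCc9ccccc9)c(OCc9ccccc9)c8)[C@@H](OCc9ccccc9)Cc2c1OCc9ccccc9 | intermediate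
19 | Criegee adduct of 18 and mCPBA (C1 unassigned, not isolated) | c1c(OCc9ccccc9)cc(OCc9ccccc9)c2c1C(O)(OOC(=O)c3cccc(Cl)c3)C[C@H]2c1c(OCc9ccccc9)c(Br)c(OCc9ccccc9)c2c1O[C@H](c8ccc(OCc9ccccc9)c(OCc9ccccc9)c8)[C@H](O[Si](C)(C)C(C)(C)C)[C@H]2c1c(OCc9ccccc9)c(Br)c2O[C@H](c8ccc(OCc9ccccc9)c(OCc9ccccc9)c8)[C@@H](OCc9ccccc9)Cc2c1OCc9ccccc9 | intermediate
20 | key-step product: (4R)-5,7-bis(benzyloxy)-4-arylchroman-2-one on the same dimer | c1c(OCc9ccccc9)cc(OCc9ccccc9)c2c1OC(=O)C[C@H]2c1c(OCc9ccccc9)c(Br)c(OCc9ccccc9)c2c1O[C@H](c8ccc(OCc9ccccc9)c(OCc9ccccc9)c8)[C@H](O[Si](C)(C)C(C)(C)C)[C@H]2c1c(OCc9ccccc9)c(Br)c2O[C@H](c8ccc(OCc9ccccc9)c(OCc9ccccc9)c8)[C@@H](OCc9ccccc9)Cc2c1OCc9ccccc9 | intermediate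
21 | potassium enolate of 20 (not isolated) | [K+].c1c(OCc9ccccc9)cc(OCc9ccccc9)c2c1OC([O-])=C[C@H]2c1c(OCc9ccccc9)c(Br)c(OCc9ccccc9)c2c1O[C@H](c8ccc(OCc9ccccc9)c(OCc9ccccc9)c8)[C@H](O[Si](C)(C)C(C)(C)C)[C@H]2c1c(OCc9ccccc9)c(Br)c2O[C@H](c8ccc(OCc9ccccc9)c(OCc9ccccc9)c8)[C@@H](OCc9ccccc9)Cc2c1OCc9ccccc9 | intermediate
22 | (3R,4R)-3-hydroxy lactone | c1c(OCc9ccccc9)cc(OCc9ccccc9)c2c1OC(=O)[C@H](O)[C@H]2c1c(OCc9ccccc9)c(Br)c(OCc9ccccc9)c2c1O[C@H](c8ccc(OCc9ccccc9)c(OCc9ccccc9)c8)[C@H](O[Si](C)(C)C(C)(C)C)[C@H]2c1c(OCc9ccccc9)c(Br)c2O[C@H](c8ccc(OCc9ccccc9)c(OCc9ccccc9)c8)[C@@H](OCc9ccccc9)Cc2c1OCc9ccccc9 | intermediate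
23 | (3R,4R)-3-O-TBS lactone | c1c(OCc9ccccc9)cc(OCc9ccccc9)c2c1OC(=O)[C@H](O[Si](C)(C)C(C)(C)C)[C@H]2c1c(OCc9ccccc9)c(Br)c(OCc9ccccc9)c2c1O[C@H](c8ccc(OCc9ccccc9)c(OCc9ccccc9)c8)[C@H](O[Si](C)(C)C(C)(C)C)[C@H]2c1c(OCc9ccccc9)c(Br)c2O[C@H](c8ccc(OCc9ccccc9)c(OCc9ccccc9)c8)[C@@H](OCc9ccccc9)Cc2c1OCc9ccccc9 | intermediate
24 | 4-bromocatechol | Oc1ccc(Br)cc1O | starting material
25 | 4-bromo-1,2-bis(benzyloxy)benzene | Brc1ccc(OCc9ccccc9)c(OCc9ccccc9)c1 | intermediate
26 | 3,4-bis(benzyloxy)phenylmagnesium bromide (not isolated) | Br[Mg]c1ccc(OCc9ccccc9)c(OCc9ccccc9)c1 | intermediate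
27 | top-ring 2-aryl-2-hydroxy hemiketal (C2 epimers) | c1c(OCc9ccccc9)cc(OCc9ccccc9)c2c1OC(O)(c8ccc(OCc9ccccc9)c(OCc9ccccc9)c8)[C@H](O[Si](C)(C)C(C)(C)C)[C@H]2c1c(OCc9ccccc9)c(Br)c(OCc9ccccc9)c2c1O[C@H](c8ccc(OCc9ccccc9)c(OCc9ccccc9)c8)[C@H](O[Si](C)(C)C(C)(C)C)[C@H]2c1c(OCc9ccccc9)c(Br)c2O[C@H](c8ccc(OCc9ccccc9)c(OCc9ccccc9)c8)[C@@H](OCc9ccccc9)Cc2c1OCc9ccccc9 | intermediate
28 | EC*-(4β→8)-6-bromo-EC*-(4β→6)-8-bromo-CAT* | c1c(OCc9ccccc9)cc(OCc9ccccc9)c2c1O[C@H](c8ccc(OCc9ccccc9)c(OCc9ccccc9)c8)[C@H](O[Si](C)(C)C(C)(C)C)[C@H]2c1c(OCc9ccccc9)c(Br)c(OCc9ccccc9)c2c1O[C@H](c8ccc(OCc9ccccc9)c(OCc9ccccc9)c8)[C@H](O[Si](C)(C)C(C)(C)C)[C@H]2c1c(OCc9ccccc9)c(Br)c2O[C@H](c8ccc(OCc9ccccc9)c(OCc9ccccc9)c8)[C@@H](OCc9ccccc9)Cc2c1OCc9ccccc9 | intermediate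
29 | top-3,mid-3-diol | c1c(OCc9ccccc9)cc(OCc9ccccc9)c2c1O[C@H](c8ccc(OCc9ccccc9)c(OCc9ccccc9)c8)[C@H](O)[C@H]2c1c(OCc9ccccc9)c(Br)c(OCc9ccccc9)c2c1O[C@H](c8ccc(OCc9ccccc9)c(OCc9ccccc9)c8)[C@H](O)[C@H]2c1c(OCc9ccccc9)c(Br)c2O[C@H](c8ccc(OCc9ccccc9)c(OCc9ccccc9)c8)[C@@H](OCc9ccccc9)Cc2c1OCc9ccccc9 | intermediate
30 | 3,4,5-tris(benzyloxy)benzoic acid | OC(=O)c1cc(OCc9ccccc9)c(OCc9ccccc9)c(OCc9ccccc9)c1 | starting material
31 | fully protected digallate | c1c(OCc9ccccc9)cc(OCc9ccccc9)c2c1O[C@H](c8ccc(OCc9ccccc9)c(OCc9ccccc9)c8)[C@H](OC(=O)c7cc(OCc9ccccc9)c(OCc9ccccc9)c(OCc9ccccc9)c7)[C@H]2c1c(OCc9ccccc9)c(Br)c(OCc9ccccc9)c2c1O[C@H](c8ccc(OCc9ccccc9)c(OCc9ccccc9)c8)[C@H](OC(=O)c7cc(OCc9ccccc9)c(OCc9ccccc9)c(OCc9ccccc9)c7)[C@H]2c1c(OCc9ccccc9)c(Br)c2O[C@H](c8ccc(OCc9ccccc9)c(OCc9ccccc9)c8)[C@@H](OCc9ccccc9)Cc2c1OCc9ccccc9 | intermediate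
32 | CNP0154615.1 | O=C(O[C@@H]1[C@@H](c2c(O)cc(O)c3c2O[C@H](c2ccc(O)c(O)c2)[C@H](OC(=O)c2cc(O)c(O)c(O)c2)[C@H]3c2c(O)cc3c(c2O)C[C@H](O)[C@@H](c2ccc(O)c(O)c2)O3)c2c(O)cc(O)cc2O[C@@H]1c1ccc(O)c(O)c1)c1cc(O)c(O)c(O)c1 | target

Total step count: 23.
Longest linear sequence: 18 steps from (−)-epicatechin (steps 1–5, 7–10, 14–17, 19–23).

Steps most likely to fail

**1. Step 15 (oxygen insertion).**
- What may go wrong: electrophilic oxygen transfer to the catechol-ether B rings, or to ring A of the freshly formed lactone, may outrun the slow addition of the peracid to an aryl ketone. Partial migration of the methylene group is also possible.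
- The fallback avoids oxygen insertion altogether. It sets out from aldehyde 7 and comes back at lactone 20.
- NBS in CH2Cl2 brominates C6 and gives the 6-bromo-8-formyl flavan F1.
- Knoevenagel condensation with Meldrum's acid (piperidinium acetate, toluene, rt) gives the arylidene Meldrum's acid F2.
- F2 is heated with commercial 3,5-bis(benzyloxy)phenol in pyridine. This brings about conjugate C-alkylation ortho to the phenolic OH, lactonisation, and loss of acetone and CO2. The product is the monomeric 4-arylchroman-2-one F3 as a pair of C4 epimers, from which the 4R isomer is separated by chromatography.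
- Coupling of F3 with 17 under the conditions of step 14 gives 20.
- The price is the loss of catalyst control at C4.

**2. Step 20 (silane reduction).**
- What may go wrong: the large C4 aryl group lies on the β face and may divert hydride delivery to the α face, so facial selectivity at C2 may be poor.
- The fallback forms O1–C2 by stereospecific substitution. It sets out from hemiketal 27 and comes back at diol 29.
- HF·pyridine in THF removes both silyl groups and gives the α-hydroxy ketone F4 (open keto-phenol form).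
- Zn(BH4)2 in Et2O at −20 °C reduces F4 under chelation control, with zinc bridging the C2 carbonyl oxygen and O3 and hydride entering beside the C3 hydrogen. This gives the 2,3-anti (2S,3R) triol F5.
- Mitsunobu cyclisation (PPh3, DIAD, THF, 0 °C) follows. The C8a phenol displaces the activated benzylic C2 hydroxyl with inversion and closes the 2,3-cis flavan, which is 29.

**3. Step 9 (asymmetric ring closure).**
- What may go wrong: protodeboronation of the di-ortho-substituted boronate may be faster than transfer of the aryl group to rhodium. The chiral flavan may also override the facial preference of the ligand.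
- The fallback sets out from bromochalcone 10, comes back at indanone 12, and bypasses 11.
- It is an asymmetric reductive Heck cyclisation (Pd(OAc)2, an (R)-MeO-BIPHEP-type bisphosphine, HCO2Na, DMF, 80 °C). The aryl–palladium species made directly from the C–Br bond adds to the enone and the resulting palladium enolate is reduced off.
- It makes no compound outside the list (F0).

Further compounds
F1 | step 15 | 6-bromo-8-formyl-4β-(2-ethoxyethoxy)-EC* | O=Cc1c(OCc9ccccc9)c(Br)c(OCc9ccccc9)c2c1O[C@H](c8ccc(OCc9ccccc9)c(OCc9ccccc9)c8)[C@H](O[Si](C)(C)C(C)(C)C)[C@H]2OCCOCC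
F2 | step 15 | arylidene Meldrum's acid of F1 | CC1(C)OC(=O)C(=Cc2c(OCc9ccccc9)c(Br)c(OCc9ccccc9)c3c2O[C@H](c8ccc(OCc9ccccc9)c(OCc9ccccc9)c8)[C@H](O[Si](C)(C)C(C)(C)C)[C@H]3OCCOCC)C(=O)O1
F3 | step 15 | (4R)-5,7-bis(benzyloxy)-4-[6-bromo-4β-(2-ethoxyethoxy)-EC*-8-yl]chroman-2-one | c1c(OCc9ccccc9)cc(OCc9ccccc9)c2c1OC(=O)C[C@H]2c1c(OCc9ccccc9)c(Br)c(OCc9ccccc9)c2c1O[C@H](c8ccc(OCc9ccccc9)c(OCc9ccccc9)c8)[C@H](O[Si](C)(C)C(C)(C)C)[C@H]2OCCOCC
F4 | step 20 | desilylated α-hydroxy ketone (open keto-phenol form of the hemiketal) | O=C(c8ccc(OCc9ccccc9)c(OCc9ccccc9)c8)[C@H](O)[C@H](c1c(O)cc(OCc9ccccc9)cc1OCc9ccccc9)c1c(OCc9ccccc9)c(Br)c(OCc9ccccc9)c2c1O[C@H](c8ccc(OCc9ccccc9)c(OCc9ccccc9)c8)[C@H](O)[C@H]2c1c(OCc9ccccc9)c(Br)c2O[C@H](c8ccc(OCc9ccccc9)c(OCc9ccccc9)c8)[C@@H](OCc9ccccc9)Cc2c1OCc9ccccc9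
F5 | step 20 | 2,3-anti (2S,3R) benzylic alcohol with free C8a phenol | O[C@@H](c8ccc(OCc9ccccc9)c(OCc9ccccc9)c8)[C@H](O)[C@H](c1c(O)cc(OCc9ccccc9)cc1OCc9ccccc9)c1c(OCc9ccccc9)c(Br)c(OCc9ccccc9)c2c1O[C@H](c8ccc(OCc9ccccc9)c(OCc9ccccc9)c8)[C@H](O)[C@H]2c1c(OCc9ccccc9)c(Br)c2O[C@H](c8ccc(OCc9ccccc9)c(OCc9ccccc9)c8)[C@@H](OCc9ccccc9)Cc2c1OCc9ccccc9
F0 | step 9 | none | none
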